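**Plan**
Rings: A = 3-aryloxy-4,5-dihydroxyphenyl, B = para-phenylene, C = 2-aryloxy-3,4-dihydroxyphenyl, D = ortho-phenylene; the macrocycle is 17-membered.
Retrosynthesis cuts, in order: the four O–CH3 bonds (phenols carried as methyl ethers); the CH2–CH2 bond between rings B and C (as CH=CH, from a dialdehyde); the ring C–O bond of the C–O–D ether; the ring A–ring D ethano bridge (as a stilbene); the ring B–O bond of the A–O–B ether.
Enabling feature: the two carbons joined in the ring closure are the benzylic carbons on ring B (para to the A–O–B ether oxygen) and on ring C (ortho to the C–O–D ether oxygen). Each can therefore start as a cyano or formyl carbon that first activates its ring for SNAr ether formation and then serves as one of two identical ends for reductive carbonyl coupling, so the ends need no differentiation.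
Forward order: A–O–B ether, A–D bridge (Wittig, hydrogenation), nitrile to aldehyde, C–O–D ether, 17-membered ring by McMurry coupling, alkene hydrogenation, global demethylation.
Stereochemistry: the target has no stereocentre; the alkene geometries of steps 2 and 6 are erased by hydrogenation.

Key step: step 6

Assumption: the 17-membered ring is taken as conformationally mobile, so the target is treated as achiral and no stereocontrol is planned.

**Step 1**
Reactants: 1 3-hydroxy-4,5-dimethoxybenzaldehyde; 2 4-fluorobenzonitrile
Product: 3 4-(5-formyl-2,3-dimethoxyphenoxy)benzonitrile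
Conditions: K2CO3, DMF, 100 °C, N2
Reagents that add atoms: none
Why: SNAr, in which the phenoxide of 1 displaces the fluoride para to the cyano group of 2; the nitrile is the masked formyl carbon of ring B and is inert to the olefination and hydrogenation that follow.

**Step 2**
Reactants: 3 4-(5-formyl-2,3-dimethoxyphenoxy)benzonitrile; 4 (2-hydroxybenzyl)triphenylphosphonium bromide
Product: 6 4-[5-[2-(2-hydroxyphenyl)ethenyl]-2,3-dimethoxyphenoxy]benzonitrile (E/Z mixture), via potassium phenoxide ylide 5 (not isolated)
Conditions: KOtBu (2.2 equiv), THF, 0 °C to rt; then 1 M HCl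
Reagents that add atoms: none
Why: Wittig olefination, in which two equivalents of base turn 4 into the phenoxide ylide 5 that adds to the only aldehyde present; the alkene geometry is of no consequence because it is saturated in step 3.

**Step 3**
Reactants: 6 4-[5-[2-(2-hydroxyphenyl)ethenyl]-2,3-dimethoxyphenoxy]benzonitrile
Product: 7 4-[5-[2-(2-hydroxyphenyl)ethyl]-2,3-dimethoxyphenoxy]benzonitrile
Conditions: H2 (1 atm), 10% Pd/C, EtOAc, rt, stopped after one equivalent of H2
Reagents that add atoms: none
Why: catalytic hydrogenation of a stilbene is fast at 1 atm in a neutral aprotic solvent, where the aryl nitrile and the diaryl ether should stay intact.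

**Step 4**
Reactants: 7 4-[5-[2-(2-hydroxyphenyl)ethyl]-2,3-dimethoxyphenoxy]benzonitrile
Product: 9 4-[5-[2-(2-hydroxyphenyl)ethyl]-2,3-dimethoxyphenoxy]benzaldehyde, via N-aluminated aldimine 8 (not isolated)
Conditions: DIBAL-H (3 equiv), CH2Cl2, −78 to 0 °C; then 1 M HCl, rt
Reagents that add atoms: water, O
Why: DIBAL-H partial reduction of an aryl nitrile stops at the aldimine stage 8, which hydrolyses to the aldehyde on acidic work-up; the phenol only consumes one equivalent of hydride as its aluminium phenoxide.

**Step 5**
Reactants: 9 4-[5-[2-(2-hydroxyphenyl)ethyl]-2,3-dimethoxyphenoxy]benzaldehyde; 10 2-fluoro-3,4-dimethoxybenzaldehyde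
Product: 11 2-[2-[2-[3-(4-formylphenoxy)-4,5-dimethoxyphenyl]ethyl]phenoxy]-3,4-dimethoxybenzaldehyde
Conditions: Cs2CO3, DMSO, 110 °C, N2
Reagents that add atoms: none
Why: SNAr, in which the caesium phenoxide of ring D displaces the fluoride ortho to the formyl group of 10 (the adjacent methoxy group adds inductive activation); the ring B aldehyde has no α-hydrogen and should be a spectator under anhydrous carbonate.

**Step 6**
Reactants: 11 2-[2-[2-[3-(4-formylphenoxy)-4,5-dimethoxyphenyl]ethyl]phenoxy]-3,4-dimethoxybenzaldehyde
Product: 13 macrocyclic stilbene (tetra-O-methyl ether of the target with CH=CH between rings B and C, geometry not defined), via titanium pinacolate 12 (not isolated)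
Conditions: TiCl4, Zn dust, pyridine, THF, reflux; 11 added by syringe pump over about 20 h to a final concentration near 2 mM
Reagents that add atoms: none
Why: Low-valent titanium from TiCl4/Zn transfers one electron to each formyl group, the two titanium-bound ketyl radicals couple to the cyclic titanium 1,2-diolate 12, and this loses both oxygens to titanium at reflux to leave the CH=CH bridge (McMurry reaction). The closest known reaction type is the intramolecular McMurry coupling of aromatic dialdehydes to macrocyclic stilbenes and cyclophanes. The one ring formed is the 17-membered macrocycle, closed end to end with both formyl carbons becoming ring members (endocyclic alkene) under pseudo-high dilution. No stereocentre is formed, and the alkene geometry is irrelevant because step 7 saturates it. The selectivity needed is ring closure over intermolecular coupling, which should be secured by the low stationary concentration, by the two diaryl ether oxygens and the ortho linkages of rings C and D that fold the chain back on itself, and by the flexible saturated A–D bridge. Methyl and diaryl ethers are inert to the reagent and no other reducible group is present.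

**Step 7**
Reactants: 13 macrocyclic stilbene
Product: 14 tetra-O-methyl ether of the target (CH2–CH2 between rings B and C)
Conditions: H2 (1 atm), 10% Pd/C, EtOAc–MeOH, rt
Reagents that add atoms: none
Why: catalytic hydrogenation of the stilbene double bond, on which both alkene isomers converge; aryl methyl ethers and diaryl ethers are not hydrogenolysed under these conditions.

**Step 8**
Reactants: 14 tetra-O-methyl ether of the target
Product: 15 target, the 17-membered bis(bibenzyl) macrocycle with catechol units on rings A and C
Conditions: BBr3 (excess), CH2Cl2, −78 °C to rt, argon; then H2O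
Reagents that add atoms: none
Why: BBr3 demethylation of aryl methyl ethers (boron coordination, then SN2 attack of bromide at methyl); the diaryl ethers offer no sp3 carbon for cleavage, and oxygen-free work-up protects the two catechols.

**Compound list**
1 | 3-hydroxy-4,5-dimethoxybenzaldehyde | COc1cc(C=O)cc(O)c1OC | starting material
2 | 4-fluorobenzonitrile | N#Cc1ccc(F)cc1 | starting material
3 | 4-(5-formyl-2,3-dimethoxyphenoxy)benzonitrile | COc1cc(C=O)cc(Oc2ccc(C#N)cc2)c1OC | intermediate
4 | (2-hydroxybenzyl)triphenylphosphonium bromide | [Br-].Oc1ccccc1C[P+](c1ccccc1)(c1ccccc1)c1ccccc1 | starting material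
5 | potassium 2-[(triphenyl-λ5-phosphanylidene)methyl]phenolate (ylide, not isolated) | [K+].[O-]c1ccccc1C=P(c1ccccc1)(c1ccccc1)c1ccccc1 | intermediate
6 | 4-[5-[2-(2-hydroxyphenyl)ethenyl]-2,3-dimethoxyphenoxy]benzonitrile (E/Z mixture, drawn without geometry) | COc1cc(C=Cc2ccccc2O)cc(Oc2ccc(C#N)cc2)c1OC | intermediate
7 | 4-[5-[2-(2-hydroxyphenyl)ethyl]-2,3-dimethoxyphenoxy]benzonitrile | COc1cc(CCc2ccccc2O)cc(Oc2ccc(C#N)cc2)c1OC | intermediate
8 | aldimine of 9 (present as its N-aluminium derivative, drawn without the metal, not isolated) | COc1cc(CCc2ccccc2O)cc(Oc2ccc(C=N)cc2)c1OC | intermediate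
9 | 4-[5-[2-(2-hydroxyphenyl)ethyl]-2,3-dimethoxyphenoxy]benzaldehyde | COc1cc(CCc2ccccc2O)cc(Oc2ccc(C=O)cc2)c1OC | intermediate
10 | 2-fluoro-3,4-dimethoxybenzaldehyde | COc1ccc(C=O)c(F)c1OC | starting material
11 | 2-[2-[2-[3-(4-formylphenoxy)-4,5-dimethoxyphenyl]ethyl]phenoxy]-3,4-dimethoxybenzaldehyde | COc1cc(CCc2ccccc2Oc2c(C=O)ccc(OC)c2OC)cc(Oc2ccc(C=O)cc2)c1OC | intermediate
12 | titanium pinacolate of the macrocycle (drawn as the metal-free 1,2-diol, mixture of diastereomers, not isolated) | COc1cc2cc(c1OC)Oc1ccc(cc1)C(O)C(O)c1ccc(OC)c(OC)c1Oc1ccccc1CC2 | intermediate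
13 | macrocyclic stilbene, tetra-O-methyl ether of the target with CH=CH between rings B and C (geometry not defined) | COc1cc2cc(c1OC)Oc1ccc(cc1)C=Cc1ccc(OC)c(OC)c1Oc1ccccc1CC2 | intermediate
14 | tetra-O-methyl ether of the target | COc1cc2cc(c1OC)Oc1ccc(cc1)CCc1ccc(OC)c(OC)c1Oc1ccccc1CC2 | intermediate
15 | target (no stereocentre) | Oc1cc2cc(c1O)Oc1ccc(cc1)CCc1ccc(O)c(O)c1Oc1ccccc1CC2 | target

**Step count**
Total: 8 steps. Longest linear sequence: 8 steps (from 1).

**Steps most likely to fail**

1. Step 6. Intermolecular carbonyl coupling to oligomers may outrun ring closure, or the reaction may stop at the pinacol stage. The fallback sets out from 11 and forms the same bond at the saturated level by a different reaction type. Reduction with NaBH4 (MeOH–THF, 0 °C) would give the diol [2-[2-[2-[3-[4-(hydroxymethyl)phenoxy]-4,5-dimethoxyphenyl]ethyl]phenoxy]-3,4-dimethoxyphenyl]methanol F1. PBr3 (CH2Cl2, 0 °C) would convert it into the bis(bromomethyl) compound 1-(bromomethyl)-2-[2-[2-[3-[4-(bromomethyl)phenoxy]-4,5-dimethoxyphenyl]ethyl]phenoxy]-3,4-dimethoxybenzene F2. Intramolecular Wurtz coupling (Na, catalytic tetraphenylethylene, THF, high dilution) would then close the ring and come back to the route at 14, bypassing 13.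

2. Step 5. Displacement may be sluggish at a fluoride flanked by the formyl and methoxy groups and deactivated by the para-methoxy group, and the aldehydes may degrade at the temperature then needed. The fallback sets out from 9 and replaces addition–elimination by copper-catalysed Ullmann C–O coupling, which does not depend on the electron demand of ring C. Phenol 9 and commercial 2-bromo-3,4-dimethoxybenzaldehyde (COc1ccc(C=O)c(Br)c1OC) with CuI, N,N-dimethylglycine and Cs2CO3 in dioxane at 100 °C should give 11 directly, where the route is rejoined; no compound outside the list is made (F0).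

3. Step 2. The phenoxide–phosphonium betaine may lose triphenylphosphine (ortho-quinone methide pathway) before the ylide is formed, and the dianionic ylide may react incompletely. The fallback sets out from 3 and uses an O-protected phosphonate carbanion, with deprotection merged into the hydrogenation. Diethyl [2-(benzyloxy)benzyl]phosphonate F3 would be made by Arbuzov reaction of commercial 2-(benzyloxy)benzyl bromide with triethyl phosphite (neat, 130 °C). Horner–Wadsworth–Emmons olefination of 3 with F3 (NaH, THF, 0 °C to rt) would give 4-[5-[(E)-2-[2-(benzyloxy)phenyl]ethenyl]-2,3-dimethoxyphenoxy]benzonitrile F4. Hydrogenation (H2, Pd/C, EtOAc–EtOH) would saturate the alkene and cleave the benzyl ether in one operation, coming back to the route at 7.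

**Further compounds**
F1 | step 6 | [2-[2-[2-[3-[4-(hydroxymethyl)phenoxy]-4,5-dimethoxyphenyl]ethyl]phenoxy]-3,4-dimethoxyphenyl]methanol | COc1cc(CCc2ccccc2Oc2c(CO)ccc(OC)c2OC)cc(Oc2ccc(CO)cc2)c1OC
F2 | step 6 | 1-(bromomethyl)-2-[2-[2-[3-[4-(bromomethyl)phenoxy]-4,5-dimethoxyphenyl]ethyl]phenoxy]-3,4-dimethoxybenzene | COc1cc(CCc2ccccc2Oc2c(CBr)ccc(OC)c2OC)cc(Oc2ccc(CBr)cc2)c1OC
F0 | step 5 | none | none
F3 | step 2 | diethyl [2-(benzyloxy)benzyl]phosphonate | CCOP(=O)(OCC)Cc1ccccc1OCc1ccccc1
F4 | step 2 | 4-[5-[(E)-2-[2-(benzyloxy)phenyl]ethenyl]-2,3-dimethoxyphenoxy]benzonitrile | COc1cc(/C=C/c2ccccc2OCc2ccccc2)cc(Oc2ccc(C#N)cc2)c1OC
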